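**Retrosynthetic overview**
- Last bond: C(sp3)–C(sp2) Negishi coupling between a 2-triflyloxy-1-alkene on the peroxide half and a 2-(cyclohexyl)ethylzinc reagent from the carbocyclic half.
- The 1,2-dioxane is the only ring that has to be built: [4+2] cycloaddition of singlet oxygen to a (3E,5Z)-1,3-diene, then diimide saturation. The E,Z geometry fixes C3 relative to C6; the bought methyl-bearing stereocentre biases the face.
- Diene: Normant syn-carbocupration of propyne (sets 5Z) and palladium-catalysed coupling with an (E)-vinyl iodide made from (S)-Roche ester.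
- Carbocycle: bought as (S)-carvone. Its isopropenyl stereocentre directs the ester-enolate addition that creates the tertiary carbinol, and is then excised; the exocyclic methylene is carried as a Mannich base and revealed by Cope elimination.
- Ring order: cyclohexane purchased; dioxane formed in step 5; the two halves are joined in the last step.

Assumption: the SMILES is read exactly as drawn (propanoate 2R, dioxane 3S,6R, carbinol R) and every numbered starting material is taken to be a catalogue chemical.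

**Route**

Step 1
Reactants: 1 methyl (2S)-3-hydroxy-2-methylpropanoate
Product: 2 methyl (2S)-3-[(tert-butyldimethylsilyl)oxy]-2-methylpropanoate
Conditions: TBSCl, imidazole, DMF, 0 °C to rt
Reagents that add atoms: tert-butyldimethylsilyl chloride, CC(C)(C)[Si](C)(C)Cl
Why: Imidazole-promoted silylation of the primary alcohol protects it without touching the bought stereocentre.

Step 2
Reactants: 2 methyl (2S)-3-[(tert-butyldimethylsilyl)oxy]-2-methylpropanoate
Product: 3 (2S)-3-[(tert-butyldimethylsilyl)oxy]-2-methylpropanal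
Conditions: i-Bu2AlH (1.1 equiv), CH2Cl2, −78 °C; aq. KNaC4H4O6
Reagents that add atoms: none
Why: Partial ester reduction stops at the aluminium hemiacetal at −78 °C, and the cold, non-basic work-up releases the aldehyde without epimerising the α-centre.

Step 3
Reactants: 3 (2S)-3-[(tert-butyldimethylsilyl)oxy]-2-methylpropanal
Product: 4 tert-butyl{[(2R,3E)-4-iodo-2-methylbut-3-en-1-yl]oxy}dimethylsilane
Conditions: CrCl2, CHI3, THF, 0 °C
Reagents that add atoms: iodoform, C(I)(I)I
Why: Takai olefination with the geminal dichromium species from iodoform gives the (E)-vinyl iodide under base-free conditions, so the α-stereocentre is kept (the descriptor changes only by priority).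

Step 4
Reactants: 5 2-(3-bromopropyl)-2-methyl-1,3-dioxolane; 6 propyne; 4 tert-butyl{[(2R,3E)-4-iodo-2-methylbut-3-en-1-yl]oxy}dimethylsilane
Product: 11 tert-butyl{[(2R,3E,5Z)-2,6-dimethyl-9-(2-methyl-1,3-dioxolan-2-yl)nona-3,5-dien-1-yl]oxy}dimethylsilane, via Grignard reagent 7 (not isolated), via alkylcopper 8 (not isolated), via vinylcopper 9 (not isolated), via vinylzinc bromide 10 (not isolated)
Conditions: 5, Mg, Et2O; CuBr·SMe2, Et2O–Me2S, −45 °C; 6, −25 °C; then ZnBr2, THF, Pd(PPh3)4 (5 mol %), 4, −20 °C to rt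
Reagents that add atoms: none
Why: Normant syn-carbocupration of propyne puts the alkyl chain cis to the metal (hence 5Z), and transmetalation to zinc followed by zerovalent-palladium-catalysed Negishi-type alkenyl–alkenyl coupling joins it to 4 with retention on both partners (3E).

Step 5
Reactants: 11 tert-butyl{[(2R,3E,5Z)-2,6-dimethyl-9-(2-methyl-1,3-dioxolan-2-yl)nona-3,5-dien-1-yl]oxy}dimethylsilane
Product: 12 tert-butyl{(2S)-2-[(3S,6R)-6-methyl-6-[3-(2-methyl-1,3-dioxolan-2-yl)propyl]-3,6-dihydro-1,2-dioxin-3-yl]propoxy}dimethylsilane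
Conditions: O2, visible light, tetraphenylporphyrin (cat.), CH2Cl2, −78 °C; chromatography
Reagents that add atoms: oxygen, O=O
Why: Suprafacial [4+2] cycloaddition of singlet oxygen to the s-cis diene turns the E,Z geometry into the cis relation of the C3 side chain and the C6 methyl, and oxygen is expected to add anti to the CH2OSi arm in the H-eclipsed rotamer of the bought stereocentre, giving the 3S,6R adduct as the major one (modest selectivity expected; the other facial isomer is removed by chromatography).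

Step 6
Reactants: 12 tert-butyl{(2S)-2-[(3S,6R)-6-methyl-6-[3-(2-methyl-1,3-dioxolan-2-yl)propyl]-3,6-dihydro-1,2-dioxin-3-yl]propoxy}dimethylsilane
Product: 13 tert-butyl{(2S)-2-[(3S,6R)-6-methyl-6-[3-(2-methyl-1,3-dioxolan-2-yl)propyl]-1,2-dioxan-3-yl]propoxy}dimethylsilane
Conditions: KO2CN=NCO2K, AcOH, CH2Cl2, 0 °C to rt
Reagents that add atoms: none
Why: Diimide reduction transfers H2 concertedly to the only C=C and leaves the O–O bond intact, which catalytic hydrogenation would not.

Step 7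
Reactants: 13 tert-butyl{(2S)-2-[(3S,6R)-6-methyl-6-[3-(2-methyl-1,3-dioxolan-2-yl)propyl]-1,2-dioxan-3-yl]propoxy}dimethylsilane
Product: 14 (2R)-2-[(3S,6R)-6-methyl-6-(4-oxopentyl)-1,2-dioxan-3-yl]propanoic acid
Conditions: CrO3, H2SO4, H2O, acetone, 0 °C to rt
Reagents that add atoms: water, O
Why: Under Jones oxidation the aqueous acid cleaves the dioxolane and the primary silyl ether while hexavalent chromium oxidises the freed alcohol to the acid; dialkyl peroxides tolerate these conditions.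

Step 8
Reactants: 14 (2R)-2-[(3S,6R)-6-methyl-6-(4-oxopentyl)-1,2-dioxan-3-yl]propanoic acid
Product: 15 methyl (2R)-2-[(3S,6R)-6-methyl-6-(4-oxopentyl)-1,2-dioxan-3-yl]propanoate
Conditions: Me3SiCHN2, MeOH–toluene, 0 °C
Reagents that add atoms: (trimethylsilyl)diazomethane, C[Si](C)(C)C=[N+]=[N-]
Why: Diazoalkane O-methylation of the acid needs no base, so the β-peroxy ester neither epimerises nor opens by retro-oxa-Michael reaction.

Step 9
Reactants: 15 methyl (2R)-2-[(3S,6R)-6-methyl-6-(4-oxopentyl)-1,2-dioxan-3-yl]propanoate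
Product: 17 methyl (2R)-2-[(3S,6R)-6-methyl-6-{4-[(trifluoromethanesulfonyl)oxy]pent-4-en-1-yl}-1,2-dioxan-3-yl]propanoate, via potassium enolate 16 (not isolated)
Conditions: KN(SiMe3)2 (1.05 equiv), THF, −78 °C; Comins' reagent, −78 °C
Reagents that add atoms: N-(5-chloropyridin-2-yl)-1,1,1-trifluoro-N-(trifluoromethanesulfonyl)methanesulfonamide, Clc1ccc(nc1)N(S(=O)(=O)C(F)(F)F)S(=O)(=O)C(F)(F)F
Why: Kinetic enolate triflation: the silazide is basic enough to deprotonate the methyl ketone on its methyl side but too weak to enolise the hindered ester, and the triflimide traps the enolate at −78 °C.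

Step 10
Reactants: 18 (5S)-2-methyl-5-(prop-1-en-2-yl)cyclohex-2-en-1-one
Product: 20 (5S)-2,2-dimethyl-5-(prop-1-en-2-yl)cyclohexan-1-one, via lithium enolate 19 (not isolated)
Conditions: LiBH(s-Bu)3, THF, −78 °C; MeI, −78 °C to rt
Reagents that add atoms: iodomethane, CI
Why: Conjugate hydride reduction of the enone gives the regiodefined enolate, and its C-methylation (reductive alkylation) builds the gem-dimethyl carbon without touching the bought C5 stereocentre.

Step 11
Reactants: 20 (5S)-2,2-dimethyl-5-(prop-1-en-2-yl)cyclohexan-1-one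
Product: 22 (5S,6S)-6-[(dimethylamino)methyl]-2,2-dimethyl-5-(prop-1-en-2-yl)cyclohexan-1-one, via lithium enolate 21 (not isolated)
Conditions: LiN(i-Pr)2, THF, −78 °C; CH2=NMe2+ I−, −78 to 0 °C
Reagents that add atoms: dimethylmethyleneiminium iodide, C=[N+](C)C.[I-]
Why: Mannich aminomethylation of the only possible enolate with Eschenmoser's salt occurs trans to the neighbouring isopropenyl group (also the thermodynamic diequatorial isomer), storing the future methylene in a form that survives ozone.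

Step 12
Reactants: 23 tert-butyl acetate; 22 (5S,6S)-6-[(dimethylamino)methyl]-2,2-dimethyl-5-(prop-1-en-2-yl)cyclohexan-1-one
Product: 25 tert-butyl 2-[(1S,5S,6S)-6-[(dimethylamino)methyl]-1-hydroxy-2,2-dimethyl-5-(prop-1-en-2-yl)cyclohexyl]acetate, via lithium ester enolate 24 (not isolated)
Conditions: 23, LiN(i-Pr)2, THF, −78 °C; CeCl3; 22, −78 °C
Reagents that add atoms: none
Why: Aldol-type 1,2-addition of the ester enolate occurs by axial attack on the chair locked by the equatorial isopropenyl and aminomethyl groups, on the face away from the axial C2 methyl, so the new chain ends trans to the isopropenyl group and the carbinol configuration is set by the carvone stereocentre.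

Step 13
Reactants: 25 tert-butyl 2-[(1S,5S,6S)-6-[(dimethylamino)methyl]-1-hydroxy-2,2-dimethyl-5-(prop-1-en-2-yl)cyclohexyl]acetate
Product: 27 tert-butyl 2-[(1S,6S)-6-[(dimethylamino)methyl]-1-hydroxy-2,2-dimethylcyclohexyl]acetate, via methoxy hydroperoxide 26 (not isolated)
Conditions: CF3CO2H (1.1 equiv), O3, MeOH, −78 °C; FeSO4·7H2O, PhSH, −78 °C to rt; aq. NaHCO3
Reagents that add atoms: none
Why: Hydrodealkenylation: ozonolysis in methanol gives the α-methoxy hydroperoxide, divalent iron converts it to an alkoxyl radical that undergoes β-scission, and the thiol reduces the ring radical to CH2, the amine being shielded from ozone as its ammonium salt.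

Step 14
Reactants: 27 tert-butyl 2-[(1S,6S)-6-[(dimethylamino)methyl]-1-hydroxy-2,2-dimethylcyclohexyl]acetate
Product: 29 tert-butyl 2-[(1R)-1-hydroxy-2,2-dimethyl-6-methylidenecyclohexyl]acetate, via amine N-oxide 28 (not isolated)
Conditions: mCPBA (1.0 equiv), CH2Cl2, 0 °C; then DMSO–THF, 60 °C
Reagents that add atoms: none
Why: N-oxidation followed by Cope elimination (syn, five-membered transition state) can only take the single β-hydrogen on the ring carbon, so only the exocyclic methylene forms; the carbinol is untouched (R by priority change).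

Step 15
Reactants: 29 tert-butyl 2-[(1R)-1-hydroxy-2,2-dimethyl-6-methylidenecyclohexyl]acetate
Product: 30 (1R)-1-(2-hydroxyethyl)-2,2-dimethyl-6-methylidenecyclohexan-1-ol
Conditions: LiAlH4, THF, 0 °C
Reagents that add atoms: none
Why: Hydride reduction of the ester to the primary alcohol leaves the isolated alkene and the tertiary alcohol alone.

Step 16
Reactants: 30 (1R)-1-(2-hydroxyethyl)-2,2-dimethyl-6-methylidenecyclohexan-1-ol
Product: 31 (1R)-1-(2-iodoethyl)-2,2-dimethyl-6-methylidenecyclohexan-1-ol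
Conditions: I2, PPh3, imidazole, CH2Cl2, 0 °C
Reagents that add atoms: iodine, II
Why: Appel iodination is selective for the primary alcohol; the hindered tertiary allylic alcohol does not form an oxyphosphonium ion under these neutral conditions.

Step 17
Reactants: 31 (1R)-1-(2-iodoethyl)-2,2-dimethyl-6-methylidenecyclohexan-1-ol
Product: 32 {[(1R)-1-(2-iodoethyl)-2,2-dimethyl-6-methylidenecyclohexyl]oxy}trimethylsilane
Conditions: Me3SiOTf, 2,6-lutidine, CH2Cl2, −78 °C
Reagents that add atoms: trimethylsilyl trifluoromethanesulfonate, C[Si](C)(C)OS(=O)(=O)C(F)(F)F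
Why: Silyl triflate silylation masks the hindered tertiary hydroxyl so that it cannot protonate the organozinc reagent of the next step.

Step 18
Reactants: 32 {[(1R)-1-(2-iodoethyl)-2,2-dimethyl-6-methylidenecyclohexyl]oxy}trimethylsilane; 17 methyl (2R)-2-[(3S,6R)-6-methyl-6-{4-[(trifluoromethanesulfonyl)oxy]pent-4-en-1-yl}-1,2-dioxan-3-yl]propanoate
Product: 35 methyl (2R)-2-[(3S,6R)-6-{6-[(1R)-1-hydroxy-2,2-dimethyl-6-methylidenecyclohexyl]-4-methylidenehexyl}-6-methyl-1,2-dioxan-3-yl]propanoate, via alkylzinc iodide 33 (not isolated), via silyl ether 34 (not isolated)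
Conditions: 32, Zn dust, LiCl, THF, 40 °C; then 17, PdCl2(dppf) (5 mol %), THF–NMP, rt; then HF·pyridine, THF, 0 °C
Reagents that add atoms: none
Why: Zinc insertion into the primary iodide and base-free Negishi coupling with the enol triflate create the 1,1-disubstituted alkene without disturbing the β-peroxy ester, and fluoride then removes the trimethylsilyl group; no stereocentre is involved.

**Compound list**
1 | methyl (2S)-3-hydroxy-2-methylpropanoate | COC(=O)[C@@H](C)CO | starting material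
2 | methyl (2S)-3-[(tert-butyldimethylsilyl)oxy]-2-methylpropanoate | COC(=O)[C@@H](C)CO[Si](C)(C)C(C)(C)C | intermediate
3 | (2S)-3-[(tert-butyldimethylsilyl)oxy]-2-methylpropanal | O=C[C@@H](C)CO[Si](C)(C)C(C)(C)C | intermediate
4 | tert-butyl{[(2R,3E)-4-iodo-2-methylbut-3-en-1-yl]oxy}dimethylsilane | I/C=C/[C@@H](C)CO[Si](C)(C)C(C)(C)C | intermediate
5 | 2-(3-bromopropyl)-2-methyl-1,3-dioxolane | CC1(CCCBr)OCCO1 | starting material
6 | propyne | CC#C | starting material
7 | [3-(2-methyl-1,3-dioxolan-2-yl)propyl]magnesium bromide | CC1(CCC[Mg]Br)OCCO1 | intermediate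
8 | [3-(2-methyl-1,3-dioxolan-2-yl)propyl]copper | CC1(CCC[Cu])OCCO1 | intermediate
9 | [(1Z)-2-methyl-5-(2-methyl-1,3-dioxolan-2-yl)pent-1-en-1-yl]copper | CC1(CCC/C(C)=C\[Cu])OCCO1 | intermediate
10 | bromo[(1Z)-2-methyl-5-(2-methyl-1,3-dioxolan-2-yl)pent-1-en-1-yl]zinc | CC1(CCC/C(C)=C\[Zn]Br)OCCO1 | intermediate
11 | tert-butyl{[(2R,3E,5Z)-2,6-dimethyl-9-(2-methyl-1,3-dioxolan-2-yl)nona-3,5-dien-1-yl]oxy}dimethylsilane | CC1(CCC/C(C)=C\C=C\[C@@H](C)CO[Si](C)(C)C(C)(C)C)OCCO1 | intermediate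
12 | tert-butyl{(2S)-2-[(3S,6R)-6-methyl-6-[3-(2-methyl-1,3-dioxolan-2-yl)propyl]-3,6-dihydro-1,2-dioxin-3-yl]propoxy}dimethylsilane | CC1(CCC[C@]2(C)C=C[C@@H]([C@@H](C)CO[Si](C)(C)C(C)(C)C)OO2)OCCO1 | intermediate
13 | tert-butyl{(2S)-2-[(3S,6R)-6-methyl-6-[3-(2-methyl-1,3-dioxolan-2-yl)propyl]-1,2-dioxan-3-yl]propoxy}dimethylsilane | CC1(CCC[C@]2(C)CC[C@@H]([C@@H](C)CO[Si](C)(C)C(C)(C)C)OO2)OCCO1 | intermediate
14 | (2R)-2-[(3S,6R)-6-methyl-6-(4-oxopentyl)-1,2-dioxan-3-yl]propanoic acid | CC(=O)CCC[C@]1(C)CC[C@@H]([C@@H](C)C(O)=O)OO1 | intermediate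
15 | methyl (2R)-2-[(3S,6R)-6-methyl-6-(4-oxopentyl)-1,2-dioxan-3-yl]propanoate | CC(=O)CCC[C@]1(C)CC[C@@H]([C@@H](C)C(=O)OC)OO1 | intermediate
16 | potassium 5-[(3R,6S)-6-[(2R)-1-methoxy-1-oxopropan-2-yl]-3-methyl-1,2-dioxan-3-yl]pent-1-en-2-olate | [K+].[O-]C(=C)CCC[C@]1(C)CC[C@@H]([C@@H](C)C(=O)OC)OO1 | intermediate
17 | methyl (2R)-2-[(3S,6R)-6-methyl-6-{4-[(trifluoromethanesulfonyl)oxy]pent-4-en-1-yl}-1,2-dioxan-3-yl]propanoate | C=C(OS(=O)(=O)C(F)(F)F)CCC[C@]1(C)CC[C@@H]([C@@H](C)C(=O)OC)OO1 | intermediate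
18 | (5S)-2-methyl-5-(prop-1-en-2-yl)cyclohex-2-en-1-one, (S)-(+)-carvone | CC1=CC[C@@H](CC1=O)C(C)=C | starting material
19 | lithium (5S)-2-methyl-5-(prop-1-en-2-yl)cyclohex-1-en-1-olate | [Li+].[O-]C1=C(C)CC[C@@H](C1)C(C)=C | intermediate
20 | (5S)-2,2-dimethyl-5-(prop-1-en-2-yl)cyclohexan-1-one | CC1(C)CC[C@@H](CC1=O)C(C)=C | intermediate
21 | lithium (3S)-6,6-dimethyl-3-(prop-1-en-2-yl)cyclohex-1-en-1-olate | [Li+].[O-]C1=C[C@@H](C(C)=C)CCC1(C)C | intermediate
22 | (5S,6S)-6-[(dimethylamino)methyl]-2,2-dimethyl-5-(prop-1-en-2-yl)cyclohexan-1-one | O=C1[C@H](CN(C)C)[C@@H](C(C)=C)CCC1(C)C | intermediate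
23 | tert-butyl acetate | CC(=O)OC(C)(C)C | starting material
24 | lithium 1-(tert-butoxy)ethen-1-olate | [Li+].[O-]C(=C)OC(C)(C)C | intermediate
25 | tert-butyl 2-[(1S,5S,6S)-6-[(dimethylamino)methyl]-1-hydroxy-2,2-dimethyl-5-(prop-1-en-2-yl)cyclohexyl]acetate | CC(C)(C)OC(=O)C[C@]1(O)[C@H](CN(C)C)[C@@H](C(C)=C)CCC1(C)C | intermediate
26 | tert-butyl 2-[(1S,5S,6S)-6-[(dimethylamino)methyl]-5-(1-hydroperoxy-1-methoxyethyl)-1-hydroxy-2,2-dimethylcyclohexyl]acetate, both epimers at the peroxyketal carbon, formed as its trifluoroacetate salt | CC(C)(C)OC(=O)C[C@]1(O)[C@H](CN(C)C)[C@@H](C(C)(OC)OO)CCC1(C)C | intermediate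
27 | tert-butyl 2-[(1S,6S)-6-[(dimethylamino)methyl]-1-hydroxy-2,2-dimethylcyclohexyl]acetate | CC(C)(C)OC(=O)C[C@]1(O)[C@H](CN(C)C)CCCC1(C)C | intermediate
28 | 1-[(1S,2S)-2-(2-tert-butoxy-2-oxoethyl)-2-hydroxy-3,3-dimethylcyclohexyl]-N,N-dimethylmethanamine N-oxide | CC(C)(C)OC(=O)C[C@]1(O)[C@H](C[N+](C)(C)[O-])CCCC1(C)C | intermediate
29 | tert-butyl 2-[(1R)-1-hydroxy-2,2-dimethyl-6-methylidenecyclohexyl]acetate | CC(C)(C)OC(=O)C[C@]1(O)C(=C)CCCC1(C)C | intermediate
30 | (1R)-1-(2-hydroxyethyl)-2,2-dimethyl-6-methylidenecyclohexan-1-ol | OCC[C@]1(O)C(=C)CCCC1(C)C | intermediate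
31 | (1R)-1-(2-iodoethyl)-2,2-dimethyl-6-methylidenecyclohexan-1-ol | ICC[C@]1(O)C(=C)CCCC1(C)C | intermediate
32 | {[(1R)-1-(2-iodoethyl)-2,2-dimethyl-6-methylidenecyclohexyl]oxy}trimethylsilane | ICC[C@]1(O[Si](C)(C)C)C(=C)CCCC1(C)C | intermediate
33 | iodo(2-{(1R)-2,2-dimethyl-6-methylidene-1-[(trimethylsilyl)oxy]cyclohexyl}ethyl)zinc | I[Zn]CC[C@]1(O[Si](C)(C)C)C(=C)CCCC1(C)C | intermediate
34 | methyl (2R)-2-[(3S,6R)-6-(6-{(1R)-2,2-dimethyl-6-methylidene-1-[(trimethylsilyl)oxy]cyclohexyl}-4-methylidenehexyl)-6-methyl-1,2-dioxan-3-yl]propanoate | C=C(CCC[C@]1(C)CC[C@@H]([C@@H](C)C(=O)OC)OO1)CC[C@]1(O[Si](C)(C)C)C(=C)CCCC1(C)C | intermediate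
35 | methyl (2R)-2-[(3S,6R)-6-{6-[(1R)-1-hydroxy-2,2-dimethyl-6-methylidenecyclohexyl]-4-methylidenehexyl}-6-methyl-1,2-dioxan-3-yl]propanoate | C=C(CCC[C@]1(C)CC[C@@H]([C@@H](C)C(=O)OC)OO1)CC[C@]1(O)C(=C)CCCC1(C)C | target

**Totals**
Total step count: 18. Longest linear sequence: 10 (steps 1 to 9, then step 18); the carbocyclic branch is 9 (steps 10 to 17, then 18).

**Steps most likely to fail**

Step 5. The facial bias comes from a single allylic stereocentre on an E-alkene, so the ratio of the two cycloadducts may be low or even reversed, and the trisubstituted diene terminus can divert into ene hydroperoxides.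

Step 9. Even a small amount of ester enolate would open the ring by retro-oxa-Michael reaction, and some internal enol triflate may form. The fallback sets out from 13 and comes back at 17, making the triflate before any ester exists. Pyridinium tosylate in wet acetone removes only the dioxolane to give ketone F1. KN(SiMe3)2 and Comins' reagent convert it through potassium enolate F2 into enol triflate F3. CrO3/H2SO4 cleaves the silyl ether and oxidises to acid F4, and Me3SiCHN2 gives 17.

Step 18. Zinc dust, the organozinc reagent or zerovalent palladium may reduce the O–O bond before the coupling is complete. The fallback sets out from 32 and comes back at 34, replacing the organozinc by an organoboron partner. t-BuLi (2 equiv, Et2O, −78 °C) gives alkyllithium F5, which 9-methoxy-9-BBN traps as lithium borate F6. Suzuki–Miyaura coupling of F6 with 17 (PdCl2(dppf), AsPh3, Cs2CO3, DMF–H2O, rt) gives 34, which is desilylated with HF·pyridine as in step 18.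

**Further compounds**
F1 | step 9 | tert-butyldimethyl{(2S)-2-[(3S,6R)-6-methyl-6-(4-oxopentyl)-1,2-dioxan-3-yl]propoxy}silane | CC(=O)CCC[C@]1(C)CC[C@@H]([C@@H](C)CO[Si](C)(C)C(C)(C)C)OO1
F2 | step 9 | potassium 5-[(3R,6S)-6-{(2S)-1-[(tert-butyldimethylsilyl)oxy]propan-2-yl}-3-methyl-1,2-dioxan-3-yl]pent-1-en-2-olate | [K+].[O-]C(=C)CCC[C@]1(C)CC[C@@H]([C@@H](C)CO[Si](C)(C)C(C)(C)C)OO1
F3 | step 9 | tert-butyldimethyl{(2S)-2-[(3S,6R)-6-methyl-6-{4-[(trifluoromethanesulfonyl)oxy]pent-4-en-1-yl}-1,2-dioxan-3-yl]propoxy}silane | C=C(OS(=O)(=O)C(F)(F)F)CCC[C@]1(C)CC[C@@H]([C@@H](C)CO[Si](C)(C)C(C)(C)C)OO1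
F4 | step 9 | (2R)-2-[(3S,6R)-6-methyl-6-{4-[(trifluoromethanesulfonyl)oxy]pent-4-en-1-yl}-1,2-dioxan-3-yl]propanoic acid | C=C(OS(=O)(=O)C(F)(F)F)CCC[C@]1(C)CC[C@@H]([C@@H](C)C(O)=O)OO1
F5 | step 18 | (2-{(1R)-2,2-dimethyl-6-methylidene-1-[(trimethylsilyl)oxy]cyclohexyl}ethyl)lithium | [Li]CC[C@]1(O[Si](C)(C)C)C(=C)CCCC1(C)C
F6 | step 18 | lithium 9-(2-{(1R)-2,2-dimethyl-6-methylidene-1-[(trimethylsilyl)oxy]cyclohexyl}ethyl)-9-methoxy-9-boranuidabicyclo[3.3.1]nonane | [Li+].CO[B-]1(CC[C@]2(O[Si](C)(C)C)C(=C)CCCC2(C)C)C2CCCC1CCC2
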